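## Retrosynthetic overview

1. Pilosanol B ⇒ (+)-catechin (chiral pool; brings rings A, B, C and both stereocentres) + ortho-quinone methide 12 of acylphloroglucinol 9. The C8–CH2 bond is made by Michael-type arylation, as in the presumed biosynthesis.
2. Ring D (9) is not taken from phloroglucinol. It is cut across C1–C6 to the linear, already C- and O-methylated tetraketide ester 7, closed by a polyketide-synthase-type Claisen cyclisation.
3. 7 ⇒ 4-methoxy-2-pyranone 5 (masked triketide) + methyl acetate enolate (extender unit). The pyranone OMe becomes the hindered 2-OMe and the pyranone C-methyl becomes the ring methyl, so no selective phenol methylation is needed.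
4. 5 ⇒ triketide pyranone 4 ⇒ ethyl 2-methylacetoacetate 1 + methyl isobutyrate 2 (starter unit).
5. Ring order: 2-pyranone (step 1) → benzene ring D by ring transformation (step 3) → union with the preformed rings A/B/C (step 4).

Assumption: the target SMILES is read as (2R,3S) at the flavan unit, i.e. the (+)-catechin series, and (+)-catechin is used as the purchased single enantiomer.

## Route

**Step 1**
Reactants: 1 ethyl 2-methyl-3-oxobutanoate (racemic); 2 methyl 2-methylpropanoate
Product: 4 4-hydroxy-6-isopropyl-3-methyl-2H-pyran-2-one, via ethyl 2,6-dimethyl-3,5-dioxoheptanoate 3 (not isolated)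
Conditions: 1 (2.2 equiv), LiN(iPr)2 (4.4 equiv), THF, −78 → 0 °C; 2 (1.0 equiv), 0 → 25 °C; aq HCl, extract; crude 3, DBU, PhMe, 110 °C; aq HCl
Reagents that add atoms: none
Why: The terminal carbanion of the β-keto ester dianion is acylated by the ester (Claisen condensation of a dianion), and DBU then lactonises the 3,5-diketo ester through its enol to the 4-hydroxy-2-pyranone, the same triketide ring closure that polyketide synthases perform; no stereocentre is formed.

**Step 2**
Reactants: 4 4-hydroxy-6-isopropyl-3-methyl-2H-pyran-2-one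
Product: 5 6-isopropyl-4-methoxy-3-methyl-2H-pyran-2-one
Conditions: Me2SO4 (1.2 equiv), K2CO3 (2 equiv), acetone, 56 °C
Reagents that add atoms: dimethyl sulfate, COS(=O)(=O)OC
Why: The pyranone 4-OH is a vinylogous acid whose potassium salt is O-methylated mainly at O4 (Williamson-type O-alkylation); the minor 2-methoxy-4-pyranone isomer is removed by chromatography.

**Step 3**
Reactants: 5 6-isopropyl-4-methoxy-3-methyl-2H-pyran-2-one; 6 methyl acetate
Product: 9 1-(4,6-dihydroxy-2-methoxy-3-methylphenyl)-2-methylpropan-1-one, via open-chain keto ester 7 (not isolated), via cyclohexenedione 8 (not isolated)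
Conditions: 6 (3 equiv), LiN(iPr)2 (3 equiv), THF, −78 °C; add 5, −78 → 0 °C; then MeOH, 60 °C; aq HCl
Reagents that add atoms: none
Why: Proposed new method: the ester enolate adds to the lactone C=O of 5 and the ring opens to the dienolate of 7; under the LiOMe formed on adding MeOH, C6 of 7 (alpha to the isopropyl ketone and vinylogously activated through the enol ether) attacks the methyl ester in a 6-exo-trig Claisen (Dieckmann-type) closure to 8, which aromatises by enolisation; strong base keeps the C7 ketone enolised so that the competing aldol (resorcylate) closure is held back; the closest known reaction types are the addition of ester-stabilised carbanions to the lactone carbonyl of 4-methoxy-2-pyranones with in-flask Claisen closure and the base-mediated Claisen cyclisation of 3,5,7-triketo esters to acylphloroglucinols; no stereocentre remains.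

**Step 4**
Reactants: 9 1-(4,6-dihydroxy-2-methoxy-3-methylphenyl)-2-methylpropan-1-one; 10 (+)-catechin
Product: 13 pilosanol B, via Mannich base 11 (not isolated), via ortho-quinone methide 12 (not isolated)
Conditions: 9, CH2=NMe2+ I− (1.05 equiv), NaOAc (1.1 equiv), MeCN, 25 °C; then 10 (4 equiv), degassed MeCN–H2O 4:1, 80 °C, Ar; Sephadex LH-20, then reversed-phase HPLC
Reagents that add atoms: N,N-dimethylmethylideneammonium iodide (Eschenmoser's salt), C=[N+](C)C.[I-]
Why: Mannich aminomethylation at the only free ring position of 9, thermal loss of dimethylamine to the ortho-quinone methide 12 and Michael-type Friedel–Crafts trapping by C8 of the catechin ring A give the methylene bridge; no bond at C2 or C3 is touched, so (2R,3S) is carried over from 10, and the C6-linked isomer is the expected minor product.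

## Compound list

1 | ethyl 2-methyl-3-oxobutanoate (racemic) | CCOC(=O)C(C)C(C)=O | starting material
2 | methyl 2-methylpropanoate (methyl isobutyrate) | COC(=O)C(C)C | starting material
3 | ethyl 2,6-dimethyl-3,5-dioxoheptanoate (racemic, enolisable) | CCOC(=O)C(C)C(=O)CC(=O)C(C)C | intermediate
4 | 4-hydroxy-6-isopropyl-3-methyl-2H-pyran-2-one | CC1=C(O)C=C(C(C)C)OC1=O | intermediate
5 | 6-isopropyl-4-methoxy-3-methyl-2H-pyran-2-one | COC1=C(C)C(=O)OC(C(C)C)=C1 | intermediate
6 | methyl acetate | COC(C)=O | starting material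
7 | methyl (4E)-5-methoxy-4,8-dimethyl-3,7-dioxonon-4-enoate (present as its lithium enolate) | COC(=O)CC(=O)/C(C)=C(OC)\CC(=O)C(C)C | intermediate
8 | 5-methoxy-4-methyl-6-(2-methylpropanoyl)cyclohex-4-ene-1,3-dione (racemic keto tautomer of 9) | CC(C)C(=O)C1C(=O)CC(=O)C(C)=C1OC | intermediate
9 | 1-(4,6-dihydroxy-2-methoxy-3-methylphenyl)-2-methylpropan-1-one | COc1c(C)c(O)cc(O)c1C(=O)C(C)C | intermediate
10 | (+)-catechin, (2R,3S)-2-(3,4-dihydroxyphenyl)chromane-3,5,7-triol | Oc1cc(O)c2c(c1)O[C@H](c1ccc(O)c(O)c1)[C@@H](O)C2 | starting material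
11 | 1-[3-[(dimethylamino)methyl]-2,4-dihydroxy-6-methoxy-5-methylphenyl]-2-methylpropan-1-one | COc1c(C)c(O)c(CN(C)C)c(O)c1C(=O)C(C)C | intermediate
12 | 5-hydroxy-3-methoxy-2-methyl-6-methylidene-4-(2-methylpropanoyl)cyclohexa-2,4-dien-1-one | C=C1C(=O)C(C)=C(OC)C(C(=O)C(C)C)=C1O | intermediate
13 | pilosanol B, (2R,3S) | COc1c(C)c(O)c(Cc2c(O)cc(O)c3c2O[C@H](c2ccc(O)c(O)c2)[C@@H](O)C3)c(O)c1C(=O)C(C)C | target

## Step count and risks

Total steps: 4. Longest linear sequence: 4 (1 → 4 → 5 → 9 → 13); (+)-catechin enters in the last step.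

**Most likely to fail, first: step 3.** The enolate may attack 5 at C6 or C4 instead of the lactone carbonyl. After ring opening, the β-keto ester CH2 of 7 may close by aldol onto the isopropyl ketone, giving methyl 2-hydroxy-6-isopropyl-4-methoxy-3-methylbenzoate instead of 9. Methoxide may also cleave 7 by retro-Claisen back to 5.

The fallback sets out from 5 and returns at 9. It replaces the enolisable acetate by an alkoxyacetylide, so that no aldol-competent CH2 ever exists. Lithium tert-butoxyacetylide (from 1,2-dichlorovinyl tert-butyl ether and n-BuLi, THF, −78 °C) adds to the lactone carbonyl of 5. The ring-opened ynone (4E)-1-tert-butoxy-5-methoxy-4,8-dimethylnon-4-en-1-yne-3,7-dione F1 can only close by 6-endo-dig conjugate addition of its C6 carbanion onto the alkoxy-bearing alkyne carbon, on warming the lithium dienolate or with K2CO3 in MeCN. Tautomerisation gives the aryl ether 1-(6-tert-butoxy-4-hydroxy-2-methoxy-3-methylphenyl)-2-methylpropan-1-one F2. CF3CO2H in CH2Cl2 at 0 °C removes the tert-butyl group without touching the 2-OMe and delivers 9.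

**Second: step 4.** Catechin can react at C6 as well as C8 and can be alkylated twice, and the Mannich base may need more forcing conditions than catechin tolerates before it releases 12.

The fallback sets out from 10 and returns at 13, fixing the C8 position by substitution chemistry on protected catechin.
- Benzylation (BnBr, K2CO3, DMF, then NaH and more BnBr in the same pot) gives penta-O-benzyl-(+)-catechin F3.
- NBS in CH2Cl2 at −40 °C brominates selectively at C8 to give 8-bromo-penta-O-benzyl-(+)-catechin F4.
- Bromine–lithium exchange (n-BuLi, THF, −78 °C) and DMF give the 8-carbaldehyde F5.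
- NaBH4 in THF–MeOH gives the 8-hydroxymethyl compound F6.
- F6 is ionised with catalytic BF3·OEt2 in CH2Cl2 at −20 °C in the presence of 9 (3 equiv). Friedel–Crafts benzylation at the free ring position of 9 gives penta-O-benzyl pilosanol B F7.
- Hydrogenolysis (H2, Pd(OH)2 on carbon, THF–MeOH) gives 13.

**Third: step 1.** Acylation of the dianion by the α-branched ester can be low-yielding because of proton transfer and self-condensation.

The fallback sets out from 1 and returns at 3, swapping the Claisen acylation for an aldol addition followed by oxidation. The dianion of 1 (LiN(iPr)2, THF, −78 °C) adds cleanly to 2-methylpropanal to give ethyl 5-hydroxy-2,6-dimethyl-3-oxoheptanoate F8 as a diastereomer mixture. Dess–Martin periodinane in CH2Cl2 oxidises it to 3, which is lactonised with DBU as in step 1.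

## Further compounds

F1 | step 3 | (4E)-1-tert-butoxy-5-methoxy-4,8-dimethylnon-4-en-1-yne-3,7-dione | CC(C)(C)OC#CC(=O)/C(C)=C(OC)\CC(=O)C(C)C
F2 | step 3 | 1-(6-tert-butoxy-4-hydroxy-2-methoxy-3-methylphenyl)-2-methylpropan-1-one | COc1c(C)c(O)cc(OC(C)(C)C)c1C(=O)C(C)C
F3 | step 4 | penta-O-benzyl-(+)-catechin, (2R,3S)-3,5,7-tris(benzyloxy)-2-[3,4-bis(benzyloxy)phenyl]chromane | C(c1ccccc1)Oc1cc(OCc3ccccc3)c2c(c1)O[C@H](c1ccc(OCc3ccccc3)c(OCc3ccccc3)c1)[C@@H](OCc1ccccc1)C2
F4 | step 4 | 8-bromo-penta-O-benzyl-(+)-catechin | C(c1ccccc1)Oc1cc(OCc3ccccc3)c2c(c1Br)O[C@H](c1ccc(OCc3ccccc3)c(OCc3ccccc3)c1)[C@@H](OCc1ccccc1)C2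
F5 | step 4 | penta-O-benzyl-(+)-catechin-8-carbaldehyde | C(c1ccccc1)Oc1cc(OCc3ccccc3)c2c(c1C=O)O[C@H](c1ccc(OCc3ccccc3)c(OCc3ccccc3)c1)[C@@H](OCc1ccccc1)C2
F6 | step 4 | 8-(hydroxymethyl)-penta-O-benzyl-(+)-catechin | C(c1ccccc1)Oc1cc(OCc3ccccc3)c2c(c1CO)O[C@H](c1ccc(OCc3ccccc3)c(OCc3ccccc3)c1)[C@@H](OCc1ccccc1)C2
F7 | step 4 | penta-O-benzyl pilosanol B (3,5,7,3',4'-O-benzyl) | C(c1ccccc1)Oc1cc(OCc3ccccc3)c2c(c1Cc4c(O)c(C)c(OC)c(C(=O)C(C)C)c4O)O[C@H](c1ccc(OCc3ccccc3)c(OCc3ccccc3)c1)[C@@H](OCc1ccccc1)C2
F8 | step 1 | ethyl 5-hydroxy-2,6-dimethyl-3-oxoheptanoate (diastereomer mixture) | CCOC(=O)C(C)C(=O)CC(O)C(C)C
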